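**Plan** (flavanone numbering: O1, C2–C4, C4a, C5–C8, C8a)
- Retrosynthesis: the C4 ketone is first taken back to a silyl-protected carbinol. Rings A and C are then cut together at C7–C8, C4a–C8a and C6–C7.
- Enabling feature: in ring A the C7 hydroxyl, the C8 prenyl group and the C8a ether oxygen O1 sit on three neighbouring carbons. This phenol–alkyl–alkoxy pattern is what a vinylketene and an alkynyl ether give on benzannulation. The precursor is a 2-substituted cyclobutenone whose C4–C3–C2–O1 chain ends in an O1 ynol ether.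
- Further cuts: C4–C4a (aldol of 2-(phenylselanyl)cyclobutanone), C8–prenyl and O1–C8a (ynol ether from trichloroethylene), C3–C2 carbonyl (malonate acylation). The enone is freed by selenoxide elimination, because an enone acetal would need acid that hydrates the ynol ether.
- Forward order: chain C2–C3–C4, then the ynol ether on O1, then the four-membered ring at C4, then rings C and A in one operation, then oxidation at C4.
- Stereochemistry: C2 (S) comes from asymmetric hydrogenation of the β-keto ester. Its C–O bond is never broken afterwards. C4 is not controlled and ends as the carbonyl.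

Key step: step 12

Assumption: the carbinol carbon that becomes C4 and the selenium-bearing ring carbon are carried as epimer mixtures and drawn without configuration, since both lose their configuration before the target.

**Route**

Step 1
Reactants: 1 2,2-dimethylchroman-6-carboxylic acid; 2 potassium ethyl malonate
Product: 4 ethyl 3-(2,2-dimethylchroman-6-yl)-3-oxopropanoate, via acyl imidazolide 3 (not isolated)
Conditions: 1,1'-carbonyldiimidazole, THF, 20 °C; then 2, MgCl2, Et3N, MeCN, 20 → 50 °C; 1 M HCl work-up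
Reagents that add atoms: 1,1'-carbonyldiimidazole O=C(n1ccnc1)n1ccnc1 (gives the imidazolyl group of 3 only)
Why: Masamune–Brooks acylation: the acyl imidazolide acylates the magnesium enolate of the malonate half-ester at carbon, and loss of CO2 on acidic work-up leaves the β-keto ester that carries C2, C3 and C4.

Step 2
Reactants: 4 ethyl 3-(2,2-dimethylchroman-6-yl)-3-oxopropanoate
Product: 5 ethyl (3S)-3-(2,2-dimethylchroman-6-yl)-3-hydroxypropanoate
Conditions: H2 (50 atm), RuCl2[(R)-BINAP] (1 mol %), EtOH, 50 °C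
Reagents that add atoms: none
Why: Noyori asymmetric hydrogenation of a β-keto ester: the substrate chelates the BINAP–ruthenium hydride through both carbonyl groups, so the ligand decides the face of hydride delivery, and the (R)-ligand is expected to give the (S)-carbinol here, the same spatial sense as with acetoacetates, the descriptor changing only because aryl outranks CH2CO2Et.

Step 3
Reactants: 5 ethyl (3S)-3-(2,2-dimethylchroman-6-yl)-3-hydroxypropanoate
Product: 6 (1S)-1-(2,2-dimethylchroman-6-yl)propane-1,3-diol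
Conditions: LiAlH4, THF, 0 → 20 °C
Reagents that add atoms: none
Why: Hydride reduction of the ester gives the 1,3-diol without touching the benzylic stereocentre.

Step 4
Reactants: 6 (1S)-1-(2,2-dimethylchroman-6-yl)propane-1,3-diol
Product: 7 (1S)-1-(2,2-dimethylchroman-6-yl)-3-(triisopropylsilyloxy)propan-1-ol
Conditions: i-Pr3SiCl, imidazole, DMF, 0 °C
Reagents that add atoms: triisopropylsilyl chloride CC(C)[Si](Cl)(C(C)C)C(C)C
Why: Silylation of the less hindered primary hydroxyl; the bulky triisopropylsilyl group is chosen because it resists the 1,5 oxygen-to-oxygen silyl shift that a smaller silyl group could undergo in the potassium alkoxide of step 5.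

Step 5
Reactants: 7 (1S)-1-(2,2-dimethylchroman-6-yl)-3-(triisopropylsilyloxy)propan-1-ol; 8 trichloroethylene; 9 prenyl bromide
Product: 12 triisopropyl{(3S)-3-(2,2-dimethylchroman-6-yl)-3-[(5-methylhex-4-en-1-yn-1-yl)oxy]propoxy}silane, via dichlorovinyl ether 10 (not isolated), via lithium alkynyl ether 11 (not isolated)
Conditions: KH, THF, 0 °C; 8, −50 → 20 °C; n-BuLi (2.4 equiv), −78 °C; 9, HMPA, −78 → −20 °C; NaHCO3 work-up, Et3N-deactivated silica
Reagents that add atoms: n-butyllithium [Li]CCCC (gives the lithium of 11 only)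
Why: Greene ynol ether synthesis in one flask: the potassium alkoxide adds to dichloroacetylene generated from trichloroethylene, two equivalents of n-BuLi convert the dichlorovinyl ether into the lithium alkoxyacetylide by elimination and chlorine–lithium exchange, and this is alkylated (SN2) at the primary carbon of prenyl bromide; the C2–O bond is not broken, so C2 stays (S).

Step 6
Reactants: 12 triisopropyl{(3S)-3-(2,2-dimethylchroman-6-yl)-3-[(5-methylhex-4-en-1-yn-1-yl)oxy]propoxy}silane
Product: 13 (3S)-3-(2,2-dimethylchroman-6-yl)-3-[(5-methylhex-4-en-1-yn-1-yl)oxy]propan-1-ol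
Conditions: Bu4NF, THF, 0 → 20 °C
Reagents that add atoms: none
Why: Fluoride cleavage of the silyl ether under basic conditions, to which ynol ethers are inert (they are labile to acid and heat only).

Step 7
Reactants: 13 (3S)-3-(2,2-dimethylchroman-6-yl)-3-[(5-methylhex-4-en-1-yn-1-yl)oxy]propan-1-ol
Product: 14 (3S)-3-(2,2-dimethylchroman-6-yl)-3-[(5-methylhex-4-en-1-yn-1-yl)oxy]propanal
Conditions: Dess–Martin periodinane, pyridine, CH2Cl2, 0 °C; used crude
Reagents that add atoms: none
Why: Dess–Martin oxidation buffered with pyridine gives the aldehyde under neutral, non-aqueous conditions; the β-alkynyloxy aldehyde is taken on crude because it could lose ynolate by β-elimination on silica or with base.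

Step 8
Reactants: 15 cyclobutanone
Product: 16 2-(phenylselanyl)cyclobutan-1-one
Conditions: LiN(i-Pr)2, THF, −78 °C (ketone added to base); PhSeCl, −78 °C
Reagents that add atoms: benzeneselenenyl chloride Cl[Se]c1ccccc1
Why: Reich α-selenenylation of the lithium enolate; inverse addition of the ketone to the amide base at −78 °C suppresses self-aldol.

Step 9
Reactants: 14 (3S)-3-(2,2-dimethylchroman-6-yl)-3-[(5-methylhex-4-en-1-yn-1-yl)oxy]propanal; 16 2-(phenylselanyl)cyclobutan-1-one
Product: 17 2-[(3S)-3-(2,2-dimethylchroman-6-yl)-1-hydroxy-3-[(5-methylhex-4-en-1-yn-1-yl)oxy]propyl]-2-(phenylselanyl)cyclobutan-1-one (diastereomer mixture)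
Conditions: 16, LiN(i-Pr)2, THF, −78 °C; then 14, −78 °C; AcOH quench at −78 °C
Reagents that add atoms: none
Why: Aldol addition: the amide base removes the proton on the selenium-bearing carbon, the more acidic α-position, and at −78 °C the enolate should add to the aldehyde faster than it deprotonates it; the two new centres need no control, since one becomes sp2 in step 11 and the other becomes the C4 carbonyl.

Step 10
Reactants: 17 2-[(3S)-3-(2,2-dimethylchroman-6-yl)-1-hydroxy-3-[(5-methylhex-4-en-1-yn-1-yl)oxy]propyl]-2-(phenylselanyl)cyclobutan-1-one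
Product: 18 2-[(3S)-3-(2,2-dimethylchroman-6-yl)-3-[(5-methylhex-4-en-1-yn-1-yl)oxy]-1-(triethylsilyloxy)propyl]-2-(phenylselanyl)cyclobutan-1-one
Conditions: Et3SiCl, imidazole, DMAP (cat.), CH2Cl2, 0 °C
Reagents that add atoms: chlorotriethylsilane CC[Si](Cl)(CC)CC
Why: Imidazole-promoted silylation with the chlorosilane is mild and weakly basic, so the ynol ether is spared; the ether keeps the carbinol from adding to the ketenes of step 12 and blocks retro-aldol cleavage.

Step 11
Reactants: 18 2-[(3S)-3-(2,2-dimethylchroman-6-yl)-3-[(5-methylhex-4-en-1-yn-1-yl)oxy]-1-(triethylsilyloxy)propyl]-2-(phenylselanyl)cyclobutan-1-one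
Product: 20 2-[(3S)-3-(2,2-dimethylchroman-6-yl)-3-[(5-methylhex-4-en-1-yn-1-yl)oxy]-1-(triethylsilyloxy)propyl]cyclobut-2-en-1-one, via selenoxide 19 (not isolated)
Conditions: NaIO4, NaHCO3, THF–MeOH–H2O, 0 → 20 °C; product kept cold and dark, used at once
Reagents that add atoms: sodium periodate [Na+].[O-]I(=O)(=O)=O (gives the oxygen of 19 only)
Why: Reich selenoxide syn-elimination: periodate oxidises selenium only, and the selenoxide should eliminate at or below 20 °C towards the ring CH2 and not towards the silyloxy-bearing carbon (selenoxide eliminations avoid forming enol ethers), which unveils the 2-substituted cyclobutenone without the acid that an enone acetal would need and that would hydrate the ynol ether.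

Step 12
Reactants: 20 2-[(3S)-3-(2,2-dimethylchroman-6-yl)-3-[(5-methylhex-4-en-1-yn-1-yl)oxy]-1-(triethylsilyloxy)propyl]cyclobut-2-en-1-one
Product: 25 (2S)-2-(2,2-dimethylchroman-6-yl)-8-(3-methylbut-2-en-1-yl)-4-(triethylsilyloxy)chroman-7-ol, via vinylketene 21 (not isolated), via bicyclic vinylcyclobutenone 22 (not isolated), via dienylketene 23 (not isolated), via cyclohexadienone 24 (not isolated)
Conditions: hν (350 nm lamps, Pyrex), degassed toluene (0.005 M), 20 °C; then 80 °C in the dark
Reagents that add atoms: none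
Why: Proposed new method: light opens the cyclobutenone (4-electron electrocyclic opening with release of ring strain) to vinylketene 21 at 20 °C, whose carbonyl carbon (future C7) is attacked by the nucleophilic prenyl-bearing alkyne carbon (C8) while its α-carbon (C4a) bonds to the oxygen-bearing alkyne carbon (C8a); warming then opens bicyclic enone 22 to dienylketene 23, which closes by 6-electron electrocyclisation (C6–C7) to dienone 24 and tautomerises to phenol 25. The closest known reaction type is the Danheiser benzannulation of cyclobutenone-derived vinylketenes with alkynyl ethers, established between two separate molecules; running it with the partners tethered so that both rings close is untested. Ring C closes in the [2+2] step as a six-membered ring fused to the new cyclobutenone, the four-atom tether C4–C3–C2–O1 joining the ketene α-carbon to the alkyne carbon it must bond to; ring A closes in the 6-electron electrocyclisation, for which ring C holds the vinyl and ketene arms cis on the C4a=C8a double bond. No lasting stereocentre is made: the quaternary C4a of 22 becomes aromatic, C2 is not involved and stays (S), and C4 is carried as both epimers. The step needs the 7-hydroxy-8-prenyl regiochemistry, which ketene and ynol ether polarity secure in the same sense as the tether, and it needs ketene capture to outrun the [3,3] shift and the retro-ene loss of ketene open to a benzylic alkynyl ether on heating, which is secured by making the ketene photochemically at 20 °C and heating only after the ynol ether has been consumed.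

Step 13
Reactants: 25 (2S)-2-(2,2-dimethylchroman-6-yl)-8-(3-methylbut-2-en-1-yl)-4-(triethylsilyloxy)chroman-7-ol
Product: 26 (2S)-2-(2,2-dimethylchroman-6-yl)-8-(3-methylbut-2-en-1-yl)chromane-4,7-diol
Conditions: Bu4NF, AcOH (1:1), THF, 0 °C
Reagents that add atoms: none
Why: Fluoride desilylation buffered with acetic acid, so that neither the phenoxide nor a benzylic cation at C4 (para to the C7 hydroxyl) is generated; C2 is untouched.

Step 14
Reactants: 26 (2S)-2-(2,2-dimethylchroman-6-yl)-8-(3-methylbut-2-en-1-yl)chromane-4,7-diol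
Product: 27 Euchrenone a17
Conditions: MnO2 (activated), CH2Cl2, 20 °C
Reagents that add atoms: none
Why: MnO2 oxidation of an activated benzylic alcohol: heterogeneous and neutral, it should leave the phenol and the prenyl group alone and provides no base that could open the flavanone to the chalcone and racemise C2.

**Compound list**
1 | 2,2-dimethylchroman-6-carboxylic acid | CC1(C)CCc2cc(C(=O)O)ccc2O1 | starting material
2 | potassium ethyl malonate | CCOC(=O)CC(=O)[O-].[K+] | starting material
3 | (2,2-dimethylchroman-6-yl)(1H-imidazol-1-yl)methanone (acyl imidazolide, not isolated) | O=C(c1ccc2OC(C)(C)CCc2c1)n1ccnc1 | intermediate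
4 | ethyl 3-(2,2-dimethylchroman-6-yl)-3-oxopropanoate | CCOC(=O)CC(=O)c1ccc2OC(C)(C)CCc2c1 | intermediate
5 | ethyl (3S)-3-(2,2-dimethylchroman-6-yl)-3-hydroxypropanoate | CCOC(=O)C[C@H](O)c1ccc2OC(C)(C)CCc2c1 | intermediate
6 | (1S)-1-(2,2-dimethylchroman-6-yl)propane-1,3-diol | OCC[C@H](O)c1ccc2OC(C)(C)CCc2c1 | intermediate
7 | (1S)-1-(2,2-dimethylchroman-6-yl)-3-(triisopropylsilyloxy)propan-1-ol | CC(C)[Si](OCC[C@H](O)c1ccc2OC(C)(C)CCc2c1)(C(C)C)C(C)C | intermediate
8 | trichloroethylene | ClC=C(Cl)Cl | starting material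
9 | prenyl bromide (1-bromo-3-methylbut-2-ene) | CC(C)=CCBr | starting material
10 | {(3S)-3-[(E)-1,2-dichlorovinyloxy]-3-(2,2-dimethylchroman-6-yl)propoxy}triisopropylsilane (dichlorovinyl ether, not isolated) | CC(C)[Si](OCC[C@H](O/C(Cl)=C\Cl)c1ccc2OC(C)(C)CCc2c1)(C(C)C)C(C)C | intermediate
11 | lithium {[(1S)-1-(2,2-dimethylchroman-6-yl)-3-(triisopropylsilyloxy)propoxy]ethynide} (lithium alkynyl ether, not isolated) | CC(C)[Si](OCC[C@H](OC#C[Li])c1ccc2OC(C)(C)CCc2c1)(C(C)C)C(C)C | intermediate
12 | triisopropyl{(3S)-3-(2,2-dimethylchroman-6-yl)-3-[(5-methylhex-4-en-1-yn-1-yl)oxy]propoxy}silane | CC(C)[Si](OCC[C@H](OC#CCC=C(C)C)c1ccc2OC(C)(C)CCc2c1)(C(C)C)C(C)C | intermediate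
13 | (3S)-3-(2,2-dimethylchroman-6-yl)-3-[(5-methylhex-4-en-1-yn-1-yl)oxy]propan-1-ol | OCC[C@H](OC#CCC=C(C)C)c1ccc2OC(C)(C)CCc2c1 | intermediate
14 | (3S)-3-(2,2-dimethylchroman-6-yl)-3-[(5-methylhex-4-en-1-yn-1-yl)oxy]propanal | O=CC[C@H](OC#CCC=C(C)C)c1ccc2OC(C)(C)CCc2c1 | intermediate
15 | cyclobutanone | O=C1CCC1 | starting material
16 | 2-(phenylselanyl)cyclobutan-1-one (racemic) | O=C1CCC1[Se]c1ccccc1 | intermediate
17 | 2-[(3S)-3-(2,2-dimethylchroman-6-yl)-1-hydroxy-3-[(5-methylhex-4-en-1-yn-1-yl)oxy]propyl]-2-(phenylselanyl)cyclobutan-1-one (diastereomer mixture) | OC(C[C@H](OC#CCC=C(C)C)c1ccc2OC(C)(C)CCc2c1)C1([Se]c2ccccc2)CCC1=O | intermediate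
18 | 2-[(3S)-3-(2,2-dimethylchroman-6-yl)-3-[(5-methylhex-4-en-1-yn-1-yl)oxy]-1-(triethylsilyloxy)propyl]-2-(phenylselanyl)cyclobutan-1-one (diastereomer mixture) | CC[Si](CC)(CC)OC(C[C@H](OC#CCC=C(C)C)c1ccc2OC(C)(C)CCc2c1)C1([Se]c2ccccc2)CCC1=O | intermediate
19 | selenoxide of 18 (not isolated) | CC[Si](CC)(CC)OC(C[C@H](OC#CCC=C(C)C)c1ccc2OC(C)(C)CCc2c1)C1([Se](=O)c2ccccc2)CCC1=O | intermediate
20 | 2-[(3S)-3-(2,2-dimethylchroman-6-yl)-3-[(5-methylhex-4-en-1-yn-1-yl)oxy]-1-(triethylsilyloxy)propyl]cyclobut-2-en-1-one (both epimers at the silyloxy carbon) | CC[Si](CC)(CC)OC(C[C@H](OC#CCC=C(C)C)c1ccc2OC(C)(C)CCc2c1)C1=CCC1=O | intermediate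
21 | (5S)-5-(2,2-dimethylchroman-6-yl)-2-ethenyl-5-[(5-methylhex-4-en-1-yn-1-yl)oxy]-3-(triethylsilyloxy)pent-1-en-1-one (vinylketene, not isolated) | CC[Si](CC)(CC)OC(C[C@H](OC#CCC=C(C)C)c1ccc2OC(C)(C)CCc2c1)C(C=C)=C=O | intermediate
22 | (3S)-3-(2,2-dimethylchroman-6-yl)-6-ethenyl-8-(3-methylbut-2-en-1-yl)-5-(triethylsilyloxy)-2-oxabicyclo[4.2.0]oct-1(8)-en-7-one (bicyclic vinylcyclobutenone, not isolated) | CC[Si](CC)(CC)OC1C[C@@H](c2ccc3OC(C)(C)CCc3c2)OC2=C(CC=C(C)C)C(=O)C12C=C | intermediate
23 | 2-[(2S)-2-(2,2-dimethylchroman-6-yl)-5-ethenyl-4-(triethylsilyloxy)-3,4-dihydro-2H-pyran-6-yl]-5-methylhexa-1,4-dien-1-one (dienylketene, not isolated) | CC[Si](CC)(CC)OC1C[C@@H](c2ccc3OC(C)(C)CCc3c2)OC(C(CC=C(C)C)=C=O)=C1C=C | intermediate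
24 | (2S)-2-(2,2-dimethylchroman-6-yl)-8-(3-methylbut-2-en-1-yl)-4-(triethylsilyloxy)-3,4-dihydro-2H-chromen-7(6H)-one (cyclohexadienone tautomer, not isolated) | CC[Si](CC)(CC)OC1C[C@@H](c2ccc3OC(C)(C)CCc3c2)OC2=C(CC=C(C)C)C(=O)CC=C12 | intermediate
25 | (2S)-2-(2,2-dimethylchroman-6-yl)-8-(3-methylbut-2-en-1-yl)-4-(triethylsilyloxy)chroman-7-ol (both C4 epimers) | CC(C)=CCc1c(O)ccc2c1O[C@H](c1ccc3c(c1)CCC(C)(C)O3)CC2O[Si](CC)(CC)CC | intermediate
26 | (2S)-2-(2,2-dimethylchroman-6-yl)-8-(3-methylbut-2-en-1-yl)chromane-4,7-diol (both C4 epimers) | CC(C)=CCc1c(O)ccc2c1O[C@H](c1ccc3c(c1)CCC(C)(C)O3)CC2O | intermediate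
27 | Euchrenone a17, (2S)-2-(2,2-dimethylchroman-6-yl)-7-hydroxy-8-(3-methylbut-2-en-1-yl)chroman-4-one | CC(C)=CCc1c(O)ccc2c1O[C@H](c1ccc3c(c1)CCC(C)(C)O3)CC2=O | target

**Count**
Total steps: 14. Longest linear sequence: 13 steps (steps 1–7 and 9–14, from acid 1 to target 27); step 8 is a one-step branch.

**Steps most likely to fail**

1. Step 12 (proposed new method). The tethered [2+2] may lose to dimerisation of the vinylketene, to thermal reclosure to 20, or to fragmentation of the benzylic ynol ether before it is captured.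
Fallback, known chemistry only: ring A is taken from a resorcinol and C2 is set by catalytic asymmetric conjugate addition to a chromone. It sets out from prenyl bromide 9 and comes back at target 27. Prenyl bromide 9 should C-alkylate commercial 2,4-dihydroxyacetophenone between its hydroxyls (aq KOH, 0 °C) to give 1-[2,4-dihydroxy-3-(3-methylbut-2-en-1-yl)phenyl]ethan-1-one F1. Silylation of the non-chelated 4-hydroxyl (t-BuMe2SiCl, imidazole) would give 1-[4-(tert-butyldimethylsilyloxy)-2-hydroxy-3-(3-methylbut-2-en-1-yl)phenyl]ethan-1-one F2. Condensation with Me2NCH(OMe)2 would give (E)-1-[4-(tert-butyldimethylsilyloxy)-2-hydroxy-3-(3-methylbut-2-en-1-yl)phenyl]-3-(dimethylamino)prop-2-en-1-one F3, which should close in warm AcOH to 7-(tert-butyldimethylsilyloxy)-8-(3-methylbut-2-en-1-yl)-4H-chromen-4-one F4. Commercial 6-bromo-2,2-dimethylchromane would be converted (n-BuLi; B(OMe)3; aqueous acid) into (2,2-dimethylchroman-6-yl)boronic acid F5. Palladium-catalysed asymmetric conjugate addition of F5 to F4 (Pd(OCOCF3)2, the t-BuPyOx enantiomer that delivers the 2S adduct, NH4PF6, H2O, ClCH2CH2Cl, 60 °C) should give (2S)-7-(tert-butyldimethylsilyloxy)-2-(2,2-dimethylchroman-6-yl)-8-(3-methylbut-2-en-1-yl)chroman-4-one F6. Bu4NF/AcOH would then release 27.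

2. Step 9. The enolate may act as a base and expel ynolate from 14 by β-elimination, may form at the wrong α-carbon of 16, or the adduct may revert by retro-aldol.
Fallback: the same vinylketene is reached from an α-diazo enone by Wolff rearrangement. It sets out from aldehyde 14 and comes back at vinylketene 21, hence 25, and so also bypasses steps 10 and 11. Methyl vinyl ketone would be converted by detrifluoroacetylative diazo transfer (LiN(SiMe3)2, CF3CO2CH2CF3; MeSO2N3, Et3N) into 1-diazobut-3-en-2-one F7. Its lithio derivative (LiN(i-Pr)2, THF, −78 °C) would be added to 14 to give (7S)-4-diazo-7-(2,2-dimethylchroman-6-yl)-5-hydroxy-7-[(5-methylhex-4-en-1-yn-1-yl)oxy]hept-1-en-3-one F8. Silylation (Et3SiCl, imidazole) would give (7S)-4-diazo-7-(2,2-dimethylchroman-6-yl)-7-[(5-methylhex-4-en-1-yn-1-yl)oxy]-5-(triethylsilyloxy)hept-1-en-3-one F9. Irradiation of F9 at 20 °C should expel nitrogen with migration of the vinyl group and give 21, which continues to 25 as in step 12.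

3. Step 5. Silyl migration in the potassium alkoxide, sluggish or SN2′ alkylation of the lithium alkoxyacetylide, or base-induced isomerisation of the skipped enyne may erode the ynol ether.
Fallback: C8 is joined to the prenyl group by neutral cross-coupling instead of alkylation. It sets out from 7, taken as in step 5 to lithium alkynyl ether 11, and comes back at 12. Quenching 11 with Bu3SnCl would give tributyl{[(1S)-1-(2,2-dimethylchroman-6-yl)-3-(triisopropylsilyloxy)propoxy]ethynyl}stannane F10, which is isolated. Stille coupling of F10 with prenyl bromide 9 (Pd(PPh3)4 cat., THF, 20–40 °C) should then give 12.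

**Further compounds**
F1 | step 12 | 1-[2,4-dihydroxy-3-(3-methylbut-2-en-1-yl)phenyl]ethan-1-one | CC(=O)c1ccc(O)c(CC=C(C)C)c1O
F2 | step 12 | 1-[4-(tert-butyldimethylsilyloxy)-2-hydroxy-3-(3-methylbut-2-en-1-yl)phenyl]ethan-1-one | CC(=O)c1ccc(O[Si](C)(C)C(C)(C)C)c(CC=C(C)C)c1O
F3 | step 12 | (E)-1-[4-(tert-butyldimethylsilyloxy)-2-hydroxy-3-(3-methylbut-2-en-1-yl)phenyl]-3-(dimethylamino)prop-2-en-1-one | CN(C)/C=C/C(=O)c1ccc(O[Si](C)(C)C(C)(C)C)c(CC=C(C)C)c1O
F4 | step 12 | 7-(tert-butyldimethylsilyloxy)-8-(3-methylbut-2-en-1-yl)-4H-chromen-4-one | O=c1ccoc2c(CC=C(C)C)c(O[Si](C)(C)C(C)(C)C)ccc12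
F5 | step 12 | (2,2-dimethylchroman-6-yl)boronic acid | OB(O)c1ccc2OC(C)(C)CCc2c1
F6 | step 12 | (2S)-7-(tert-butyldimethylsilyloxy)-2-(2,2-dimethylchroman-6-yl)-8-(3-methylbut-2-en-1-yl)chroman-4-one | CC(C)=CCc1c(O[Si](C)(C)C(C)(C)C)ccc2c1O[C@H](c1ccc3c(c1)CCC(C)(C)O3)CC2=O
F7 | step 9 | 1-diazobut-3-en-2-one | C=CC(=O)C=[N+]=[N-]
F8 | step 9 | (7S)-4-diazo-7-(2,2-dimethylchroman-6-yl)-5-hydroxy-7-[(5-methylhex-4-en-1-yn-1-yl)oxy]hept-1-en-3-one | C=CC(=O)C(=[N+]=[N-])C(O)C[C@H](OC#CCC=C(C)C)c1ccc2OC(C)(C)CCc2c1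
F9 | step 9 | (7S)-4-diazo-7-(2,2-dimethylchroman-6-yl)-7-[(5-methylhex-4-en-1-yn-1-yl)oxy]-5-(triethylsilyloxy)hept-1-en-3-one | C=CC(=O)C(=[N+]=[N-])C(O[Si](CC)(CC)CC)C[C@H](OC#CCC=C(C)C)c1ccc2OC(C)(C)CCc2c1
F10 | step 5 | tributyl{[(1S)-1-(2,2-dimethylchroman-6-yl)-3-(triisopropylsilyloxy)propoxy]ethynyl}stannane | CC(C)[Si](OCC[C@H](OC#C[Sn](CCCC)(CCCC)CCCC)c1ccc2OC(C)(C)CCc2c1)(C(C)C)C(C)C
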